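**Retrosynthetic overview**
1. Target 23 ⇐ Duff formylation at C8 of 7-hydroxychromone 21 ⇐ 7-O-debenzylation, 5-O-methylation and chelation-controlled 5-O-debenzylation from 5,7-bis(benzyloxy)chromone 18.
2. Ring C is the only ring made (rings A and B are bought): 18 ⇐ acid closure of O1–C2 in the ortho-hydroxyaryl β-keto acetal 16, whose free phenol is O1 while the future 5-oxygen is still benzylated.
3. Key disconnection of 16: O1–C8a and C4–C4a together, i.e. 3,5-bis(benzyloxy)-4-methylbenzyne 15 (from silyl triflate 10) inserting into the C–O bond of acid 14, which carries C2 (as acetal), C3, C4, the benzylic CH2 and ring B.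
4. Structural basis: on the fully substituted ring A (C5-OMe, C6-Me, C7-OH, C8-CHO) the ring oxygen O1 on C8a and the acyl carbon C4 on C4a sit on neighbouring carbons, and the C5 oxygen beside C4a steers an oxygen nucleophile to C8a.
5. 10 ⇐ phenol 5 ⇐ benzoate 1 (ester to ArOH by Hock rearrangement of the dimethyl carbinol); 14 ⇐ ester 11 by formylation, acetalisation and saponification.

Key step: step 10

Remark: the target is achiral; the α-stereocentre of compounds 12–17 is racemic throughout and disappears when ring C becomes the pyranone, so no stereocontrol is needed.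

**Route**

Step 1
Reactants: 1 methyl 3,5-dihydroxy-4-methylbenzoate
Product: 2 methyl 3,5-bis(benzyloxy)-4-methylbenzoate
Conditions: BnBr (2.4 equiv), K2CO3, DMF, 60 °C
Reagents that add atoms: benzyl bromide, BrCc1ccccc1
Why: Williamson ether synthesis on both phenols; the ester is inert to carbonate base.

Step 2
Reactants: 2 methyl 3,5-bis(benzyloxy)-4-methylbenzoate
Product: 3 2-[3,5-bis(benzyloxy)-4-methylphenyl]propan-2-ol
Conditions: MeMgBr (3.5 equiv), THF, 0 °C → rt; aq. NH4Cl
Reagents that add atoms: methylmagnesium bromide, C[Mg]Br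
Why: Double Grignard addition to the ester should give the dimethyl carbinol, benzyl ethers being inert.

Step 3
Reactants: 3 2-[3,5-bis(benzyloxy)-4-methylphenyl]propan-2-ol
Product: 5 3,5-bis(benzyloxy)-4-methylphenol, via tertiary hydroperoxide 4 (not isolated)
Conditions: H2O2 (50% aq.), BF3·OEt2, CH2Cl2, 0 °C; aq. Na2SO3
Reagents that add atoms: hydrogen peroxide, OO
Why: Acid exchanges the tertiary benzylic OH for OOH and hydroperoxide 4 undergoes Hock rearrangement (aryl migration to oxygen, then collapse of the hemiketal to phenol and acetone), in which the aryl group competes only against methyl, whereas an aldehyde Baeyer–Villiger on this ring, which has no ortho or para oxygen, would have to compete against hydride shift.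

Step 4
Reactants: 5 3,5-bis(benzyloxy)-4-methylphenol
Product: 6 3,5-bis(benzyloxy)-2-bromo-4-methylphenol
Conditions: NBS (1.0 equiv), CH2Cl2, −78 → −20 °C
Reagents that add atoms: N-bromosuccinimide, O=C1CCC(=O)N1Br
Why: Electrophilic aromatic bromination ortho to the free phenol; the two ortho positions are equivalent and the para position is blocked by methyl, so only over-bromination has to be held back by stoichiometry and low temperature.

Step 5
Reactants: 6 3,5-bis(benzyloxy)-2-bromo-4-methylphenol
Product: 7 [3,5-bis(benzyloxy)-2-bromo-4-methylphenoxy]trimethylsilane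
Conditions: HMDS, THF, 65 °C; evaporate
Reagents that add atoms: hexamethyldisilazane, C[Si](C)(C)N[Si](C)(C)C
Why: O-silylation of the phenol with the silazane, ammonia being the only by-product, so the silyl ether can be used crude.

Step 6
Reactants: 7 [3,5-bis(benzyloxy)-2-bromo-4-methylphenoxy]trimethylsilane
Product: 10 3,5-bis(benzyloxy)-4-methyl-2-(trimethylsilyl)phenyl trifluoromethanesulfonate, via aryllithium 8 (not isolated), via lithium 2-silylphenoxide 9 (not isolated)
Conditions: n-BuLi (1.1 equiv), THF, −78 °C; then Tf2O, −78 → 0 °C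
Reagents that add atoms: trifluoromethanesulfonic anhydride, O=S(=O)(OS(=O)(=O)C(F)(F)F)C(F)(F)F
Why: Bromine–lithium exchange, 1,3 O-to-C silyl shift (retro-Brook rearrangement) and O-triflation of the resulting phenoxide is the standard way to ortho-silylaryl triflates, and at −78 °C the exchange should outrun benzylic deprotonation.

Step 7
Reactants: 11 methyl 3-(4-methoxyphenyl)propanoate
Product: 12 methyl 2-formyl-3-(4-methoxyphenyl)propanoate (racemic; enol form in equilibrium)
Conditions: NaH, HCO2Me, THF, 0 °C → rt; cold 1 M HCl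
Reagents that add atoms: methyl formate, COC=O
Why: Crossed Claisen condensation with the non-enolisable formate, driven by deprotonation of the β-formyl ester formed.

Step 8
Reactants: 12 methyl 2-formyl-3-(4-methoxyphenyl)propanoate
Product: 13 methyl 3,3-dimethoxy-2-(4-methoxybenzyl)propanoate (racemic)
Conditions: HC(OMe)3 (neat), TsOH·H2O (cat.), 50 °C; aq. NaHCO3
Reagents that add atoms: trimethyl orthoformate, COC(OC)OC
Why: Acid-catalysed acetalisation, the orthoformate serving as methoxy donor and water scavenger.

Step 9
Reactants: 13 methyl 3,3-dimethoxy-2-(4-methoxybenzyl)propanoate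
Product: 14 3,3-dimethoxy-2-(4-methoxybenzyl)propanoic acid (racemic)
Conditions: LiOH·H2O, THF/H2O, rt; cold 1 M HCl to pH 4
Reagents that add atoms: lithium hydroxide, [Li+].[OH-]
Why: Saponification at room temperature, where the acetal is stable to base and E1cB loss of methanol is slow; cold acidification only to pH 4 should leave the acetal intact.

Step 10
Reactants: 10 3,5-bis(benzyloxy)-4-methyl-2-(trimethylsilyl)phenyl trifluoromethanesulfonate; 14 3,3-dimethoxy-2-(4-methoxybenzyl)propanoic acid
Product: 16 racemic 1-[2,4-bis(benzyloxy)-6-hydroxy-3-methylphenyl]-3,3-dimethoxy-2-(4-methoxybenzyl)propan-1-one, via 3,5-bis(benzyloxy)-4-methylbenzyne 15 (not isolated)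
Conditions: CsF (4 equiv), THF, 125 °C (sealed tube); 10 (1.5 equiv), 14 (1.0 equiv)
Reagents that add atoms: none
Why: Fluoride removes the silyl group of 10 and triflate leaves to give aryne 15; the carboxylate of 14 adds through oxygen to the aryne carbon that becomes C8a, and the aryl anion left on the neighbouring carbon (the future C4a, beside the benzyloxy group) attacks its own ester carbonyl to give a four-membered alkoxide that opens to the ortho-acylphenoxide, so that O1–C8a and C4–C4a form in one operation. The closest known reaction type is the fluoride-induced insertion of arynes into the C–O bond of carboxylic acids to give ortho-hydroxyaryl ketones, an anionic Fries-type 1,3 O-to-C acyl shift. No ring is closed (the four-membered alkoxide is transient) and no stereocentre is created: the α-carbon arrives racemic from 14 and becomes sp2 in step 11. The regioselectivity needed, oxygen on C8a and acyl on C4a, is secured by the benzyloxy group next to one aryne carbon, which by induction directs the nucleophile to the remote, unhindered aryne carbon and stabilises the anion beside itself. The chemoselectivity needed, acyl transfer ahead of protonation of the aryl anion (which would stop at the O-aryl ester), is favoured by the hot aprotic medium and by the single acidic proton per acid molecule; with no Lewis acid present, the acetal and both benzyl ethers should persist. Any chromone 18 that arises in the flask by base-induced loss of methanol would be carried into step 11 together with 16.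

Step 11
Reactants: 16 racemic 1-[2,4-bis(benzyloxy)-6-hydroxy-3-methylphenyl]-3,3-dimethoxy-2-(4-methoxybenzyl)propan-1-one
Product: 18 5,7-bis(benzyloxy)-3-(4-methoxybenzyl)-6-methyl-4H-chromen-4-one, via 2-methoxychroman-4-one 17 (not isolated)
Conditions: TsOH·H2O (0.2 equiv), toluene, 60 °C
Reagents that add atoms: none
Why: Acid-catalysed cyclodehydration of a β-keto acetal: the acetal ionises to an oxocarbenium ion, the only free phenol adds (6-exo-trig) to give 17, which loses methanol to the chromone, and because the other ortho oxygen is still benzylated the 8-methyl isomer cannot form.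

Step 12
Reactants: 18 5,7-bis(benzyloxy)-3-(4-methoxybenzyl)-6-methyl-4H-chromen-4-one
Product: 19 7-(benzyloxy)-5-hydroxy-3-(4-methoxybenzyl)-6-methyl-4H-chromen-4-one
Conditions: MgBr2·OEt2 (3 equiv), toluene/Et2O, 80 °C; 1 M HCl
Reagents that add atoms: none
Why: Chelation-controlled ether cleavage: magnesium held between C4=O and O5 activates only the peri benzyl ether, which bromide removes as benzyl bromide, while the unchelated 7-O-benzyl and the aryl methyl ether stay.

Step 13
Reactants: 19 7-(benzyloxy)-5-hydroxy-3-(4-methoxybenzyl)-6-methyl-4H-chromen-4-one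
Product: 20 7-(benzyloxy)-5-methoxy-3-(4-methoxybenzyl)-6-methyl-4H-chromen-4-one
Conditions: MeI (5 equiv), K2CO3, DMF, 50 °C
Reagents that add atoms: iodomethane, CI
Why: Williamson methylation of the hydrogen-bonded, flanked 5-OH, which needs excess iodide and warmth, while the more reactive 7-oxygen is still masked as its benzyl ether.

Step 14
Reactants: 20 7-(benzyloxy)-5-methoxy-3-(4-methoxybenzyl)-6-methyl-4H-chromen-4-one
Product: 21 7-hydroxy-5-methoxy-3-(4-methoxybenzyl)-6-methyl-4H-chromen-4-one
Conditions: BCl3 (3 equiv), C6HMe5 (3 equiv), CH2Cl2, −78 °C; H2O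
Reagents that add atoms: none
Why: Lewis-acid debenzylation with pentamethylbenzene as cation scavenger: at −78 °C the benzyl ether ionises far faster than chloride can displace a methyl ether, so both methoxy groups should stay, and the hydrogenation that would threaten the C2=C3 bond is avoided.

Step 15
Reactants: 21 7-hydroxy-5-methoxy-3-(4-methoxybenzyl)-6-methyl-4H-chromen-4-one
Product: 23 7-hydroxy-5-methoxy-3-(4-methoxybenzyl)-6-methyl-4-oxo-4H-chromene-8-carbaldehyde, via 8-aldimine 22 (not isolated)
Conditions: HMTA (4 equiv), AcOH, 100 °C; then 3 M HCl, 80 °C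
Reagents that add atoms: hexamethylenetetramine, C1N2CN3CN1CN(C2)C3; water, O
Why: Duff reaction: the iminium ion from HMTA attacks C8, the only unsubstituted carbon of ring A and ortho to the free 7-OH, internal hydride transfer gives aldimine 22, which aqueous acid hydrolyses, and in acetic acid the anisole ring B should not be formylated.

**Compound list**
1 | methyl 3,5-dihydroxy-4-methylbenzoate | COC(=O)c1cc(O)c(C)c(O)c1 | starting material
2 | methyl 3,5-bis(benzyloxy)-4-methylbenzoate | COC(=O)c1cc(OCc2ccccc2)c(C)c(OCc2ccccc2)c1 | intermediate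
3 | 2-[3,5-bis(benzyloxy)-4-methylphenyl]propan-2-ol | CC(C)(O)c1cc(OCc2ccccc2)c(C)c(OCc2ccccc2)c1 | intermediate
4 | 2-[3,5-bis(benzyloxy)-4-methylphenyl]propan-2-yl hydroperoxide | CC(C)(OO)c1cc(OCc2ccccc2)c(C)c(OCc2ccccc2)c1 | intermediate (not isolated)
5 | 3,5-bis(benzyloxy)-4-methylphenol | Cc1c(OCc2ccccc2)cc(O)cc1OCc1ccccc1 | intermediate
6 | 3,5-bis(benzyloxy)-2-bromo-4-methylphenol | Cc1c(OCc2ccccc2)cc(O)c(Br)c1OCc1ccccc1 | intermediate
7 | [3,5-bis(benzyloxy)-2-bromo-4-methylphenoxy]trimethylsilane | Cc1c(OCc2ccccc2)cc(O[Si](C)(C)C)c(Br)c1OCc1ccccc1 | intermediate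
8 | {2,4-bis(benzyloxy)-3-methyl-6-[(trimethylsilyl)oxy]phenyl}lithium | [Li]c1c(O[Si](C)(C)C)cc(OCc2ccccc2)c(C)c1OCc1ccccc1 | intermediate (not isolated)
9 | lithium 3,5-bis(benzyloxy)-4-methyl-2-(trimethylsilyl)phenoxide | [Li+].[O-]c1cc(OCc2ccccc2)c(C)c(OCc2ccccc2)c1[Si](C)(C)C | intermediate (not isolated)
10 | 3,5-bis(benzyloxy)-4-methyl-2-(trimethylsilyl)phenyl trifluoromethanesulfonate | C[Si](C)(C)c1c(OS(=O)(=O)C(F)(F)F)cc(OCc2ccccc2)c(C)c1OCc1ccccc1 | intermediate
11 | methyl 3-(4-methoxyphenyl)propanoate | COC(=O)CCc1ccc(OC)cc1 | starting material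
12 | methyl 2-formyl-3-(4-methoxyphenyl)propanoate (racemic) | COC(=O)C(C=O)Cc1ccc(OC)cc1 | intermediate
13 | methyl 3,3-dimethoxy-2-(4-methoxybenzyl)propanoate (racemic) | COC(=O)C(Cc1ccc(OC)cc1)C(OC)OC | intermediate
14 | 3,3-dimethoxy-2-(4-methoxybenzyl)propanoic acid (racemic) | COC(OC)C(Cc1ccc(OC)cc1)C(=O)O | intermediate
15 | 3,5-bis(benzyloxy)-4-methylbenzyne | CC1=C(OCc2ccccc2)C#CC=C1OCc1ccccc1 | intermediate (not isolated)
16 | 1-[2,4-bis(benzyloxy)-6-hydroxy-3-methylphenyl]-3,3-dimethoxy-2-(4-methoxybenzyl)propan-1-one (racemic) | COC(OC)C(Cc1ccc(OC)cc1)C(=O)c1c(O)cc(OCc2ccccc2)c(C)c1OCc1ccccc1 | intermediate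
17 | 5,7-bis(benzyloxy)-2-methoxy-3-(4-methoxybenzyl)-6-methylchroman-4-one (racemic diastereomer mixture) | COC1Oc2cc(OCc3ccccc3)c(C)c(OCc3ccccc3)c2C(=O)C1Cc1ccc(OC)cc1 | intermediate (not isolated)
18 | 5,7-bis(benzyloxy)-3-(4-methoxybenzyl)-6-methyl-4H-chromen-4-one | COc1ccc(Cc2coc3cc(OCc4ccccc4)c(C)c(OCc4ccccc4)c3c2=O)cc1 | intermediate
19 | 7-(benzyloxy)-5-hydroxy-3-(4-methoxybenzyl)-6-methyl-4H-chromen-4-one | COc1ccc(Cc2coc3cc(OCc4ccccc4)c(C)c(O)c3c2=O)cc1 | intermediate
20 | 7-(benzyloxy)-5-methoxy-3-(4-methoxybenzyl)-6-methyl-4H-chromen-4-one | COc1ccc(Cc2coc3cc(OCc4ccccc4)c(C)c(OC)c3c2=O)cc1 | intermediate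
21 | 7-hydroxy-5-methoxy-3-(4-methoxybenzyl)-6-methyl-4H-chromen-4-one | COc1ccc(Cc2coc3cc(O)c(C)c(OC)c3c2=O)cc1 | intermediate
22 | 7-hydroxy-8-(iminomethyl)-5-methoxy-3-(4-methoxybenzyl)-6-methyl-4H-chromen-4-one | COc1ccc(Cc2coc3c(C=N)c(O)c(C)c(OC)c3c2=O)cc1 | intermediate (not isolated)
23 | 7-hydroxy-5-methoxy-3-(4-methoxybenzyl)-6-methyl-4-oxo-4H-chromene-8-carbaldehyde | COc1ccc(Cc2coc3c(C=O)c(O)c(C)c(OC)c3c2=O)cc1 | target

**Count**
Total steps: 15. Longest linear sequence: 12 steps (steps 1–6 and 10–15, from 1 to 23); the acid branch (steps 7–9) joins at step 10.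

**Steps most likely to fail**

Step 10. The aryl anion may be protonated by the acid or by hydrogen difluoride before it reaches the ester carbonyl, so that the reaction stops at the O-aryl ester. The acyl shift may also be slow for an α-branched acyl group arriving at an anion with two ortho substituents, and excess aryne may O-arylate the product phenoxide. Fallback, setting out from 6 and 14 and returning at 16: the same aryl anion would be generated regiospecifically by halogen–metal exchange. Carbodiimide esterification of bromophenol 6 with acid 14 (EDC·HCl, DMAP, CH2Cl2) should give 3,5-bis(benzyloxy)-2-bromo-4-methylphenyl 3,3-dimethoxy-2-(4-methoxybenzyl)propanoate F1. Treatment with n-BuLi in THF at −100 °C should then trigger bromine–lithium exchange and anionic ortho-Fries acyl migration to the phenoxide of 16, with no external proton source present until work-up.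

Step 3. The electron-rich phenol may be oxidised further by acidic peroxide, or the carbinol may dehydrate to the isopropenylarene and oligomerise before the hydroperoxide forms. Fallback, setting out from 2 and returning at 5: the ester is converted with MeNH(OMe)·HCl and i-PrMgCl (THF, −20 °C) into 3,5-bis(benzyloxy)-N-methoxy-N,4-dimethylbenzamide F2. MeMgBr should then give 1-[3,5-bis(benzyloxy)-4-methylphenyl]ethan-1-one F3. Baeyer–Villiger oxidation (mCPBA, cat. TFA, CH2Cl2), in which aryl migrates in preference to methyl, should give 3,5-bis(benzyloxy)-4-methylphenyl acetate F4, and methanolysis (K2CO3, MeOH) should release 5.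

Step 14. Boron bound to C4=O may assist loss of the neighbouring 5-O-methyl group alongside debenzylation, or debenzylation may stall if the mixture is kept too cold to spare that ether. Fallback, setting out from 18 and returning at 21: the protecting group on O7 is exchanged before the methyl ether is made. Both benzyl ethers of 18 are removed with BCl3 and C6HMe5 at −78 °C (no peri methyl ether is present yet) to give 5,7-dihydroxy-3-(4-methoxybenzyl)-6-methyl-4H-chromen-4-one F5. The free 7-OH alone should react with MOMCl and i-Pr2NEt, the chelated 5-OH staying inert, to give 5-hydroxy-7-(methoxymethoxy)-3-(4-methoxybenzyl)-6-methyl-4H-chromen-4-one F6. Methylation (MeI, K2CO3, DMF) should give 5-methoxy-7-(methoxymethoxy)-3-(4-methoxybenzyl)-6-methyl-4H-chromen-4-one F7, and HCl in MeOH at 40 °C should cleave the acetal to 21 without touching either methyl ether.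

**Further compounds**
F1 | step 10 | 3,5-bis(benzyloxy)-2-bromo-4-methylphenyl 3,3-dimethoxy-2-(4-methoxybenzyl)propanoate (racemic) | COC(OC)C(Cc1ccc(OC)cc1)C(=O)Oc1cc(OCc2ccccc2)c(C)c(OCc2ccccc2)c1Br
F2 | step 3 | 3,5-bis(benzyloxy)-N-methoxy-N,4-dimethylbenzamide | CON(C)C(=O)c1cc(OCc2ccccc2)c(C)c(OCc2ccccc2)c1
F3 | step 3 | 1-[3,5-bis(benzyloxy)-4-methylphenyl]ethan-1-one | CC(=O)c1cc(OCc2ccccc2)c(C)c(OCc2ccccc2)c1
F4 | step 3 | 3,5-bis(benzyloxy)-4-methylphenyl acetate | CC(=O)Oc1cc(OCc2ccccc2)c(C)c(OCc2ccccc2)c1
F5 | step 14 | 5,7-dihydroxy-3-(4-methoxybenzyl)-6-methyl-4H-chromen-4-one | COc1ccc(Cc2coc3cc(O)c(C)c(O)c3c2=O)cc1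
F6 | step 14 | 5-hydroxy-7-(methoxymethoxy)-3-(4-methoxybenzyl)-6-methyl-4H-chromen-4-one | COCOc1cc2occ(Cc3ccc(OC)cc3)c(=O)c2c(O)c1C
F7 | step 14 | 5-methoxy-7-(methoxymethoxy)-3-(4-methoxybenzyl)-6-methyl-4H-chromen-4-one | COCOc1cc2occ(Cc3ccc(OC)cc3)c(=O)c2c(OC)c1C
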